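**Strategy.** The target is cut between C8 (the acetoxy-bearing carbon) and C9 (its CH2 neighbour). C9 is the γ-carbon of the exocyclic C10=C11 alkene of the five-membered lactone, so the array C8(O)–C9–C10=C11–C(=O)O is a vinylogous aldol retron. A catalytic enantioselective vinylogous Mukaiyama aldol reaction joins the C1–C8 enal (the 8-oxoneryl ester) to a 2-silyloxy-3-vinyl-4,5-dihydrofuran, the γ-deprotonated silyl dienol ether of the α-ethylidene lactone built from 2-deoxy-D-ribose. In one operation it forms C8–C9, sets the 8S carbinol under catalyst control and regenerates the lactone with the E-configured C10=C11 alkene.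

Key step: step 10

Remark: the chain is numbered C1 (ester OCH2) to C15 (C11 = lactone α-carbon, C12 = CHOH, C13 = ring CH–O); nerol, (2E)-3-methylpent-2-enoic acid and 2-deoxy-D-ribose are taken as purchasable single isomers.

**Route**

Step 1
Reactants: 1 nerol [(2Z)-3,7-dimethylocta-2,6-dien-1-ol]; 2 (2E)-3-methylpent-2-enoic acid
Product: 3 (2Z)-3,7-dimethylocta-2,6-dien-1-yl (2E)-3-methylpent-2-enoate
Conditions: DCC, DMAP (cat.), CH2Cl2, 0 °C to rt
Reagents that add atoms: none
Why: Steglich esterification acylates the primary allylic alcohol at oxygen, so the Z-C2=C3 alkene of nerol and the E-enoate geometry are carried over unchanged.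

Step 2
Reactants: 3 (2Z)-3,7-dimethylocta-2,6-dien-1-yl (2E)-3-methylpent-2-enoate
Product: 5 (2Z,6E)-3,7-dimethyl-8-oxoocta-2,6-dien-1-yl (2E)-3-methylpent-2-enoate, via C8 allylic alcohol 4 (not isolated)
Conditions: SeO2 (cat.), t-BuOOH, salicylic acid (cat.), CH2Cl2, rt; filter; then MnO2, CH2Cl2, rt
Reagents that add atoms: tert-butyl hydroperoxide CC(C)(C)OO (oxygen source); selenium dioxide O=[Se]=O (catalytic oxygen carrier)
Why: Riley allylic oxidation (ene reaction, then [2,3]-shift) should attack only the electron-rich terminal trisubstituted alkene at its E-methyl group, and MnO2 oxidation of the resulting allylic alcohol gives the (6E)-enal while the ester-deactivated C2=C3 alkene and the enoate stay untouched.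

Step 3
Reactants: 6 2-deoxy-D-ribose
Product: 7 2-deoxy-D-ribono-1,4-lactone [(4S,5R)-4-hydroxy-5-(hydroxymethyl)oxolan-2-one]
Conditions: Br2, H2O, rt, dark; neutralise, concentrate
Reagents that add atoms: none
Why: Bromine-water oxidation of the aldose at the anomeric carbon gives the aldonic acid, which closes to the five-membered lactone on concentration, and the two sugar stereocentres become the 4S and 5R centres (C12 and C13 of the target) without being touched.

Step 4
Reactants: 7 2-deoxy-D-ribono-1,4-lactone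
Product: 8 (4S,5R)-4-[(triethylsilyl)oxy]-5-{[(triethylsilyl)oxy]methyl}oxolan-2-one
Conditions: Et3SiCl, imidazole, DMF, 0 °C to rt
Reagents that add atoms: chlorotriethylsilane CC[Si](Cl)(CC)CC
Why: Imidazole-promoted silylation protects both hydroxyl groups as triethylsilyl ethers under conditions that leave the lactone closed.

Step 5
Reactants: 8 (4S,5R)-4-[(triethylsilyl)oxy]-5-{[(triethylsilyl)oxy]methyl}oxolan-2-one
Product: 9 (2S,3S)-5-oxo-3-[(triethylsilyl)oxy]oxolane-2-carbaldehyde
Conditions: (COCl)2, DMSO, CH2Cl2, −78 to −40 °C; then iPr2NEt, −78 to 0 °C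
Reagents that add atoms: none
Why: In the Swern oxidation of silyl ethers the chlorosulfonium reagent cleaves the unhindered primary triethylsilyl ether and oxidises it in place to the aldehyde while the secondary triethylsilyl ether is kept, and the hindered amine at low temperature limits epimerisation at the α-carbon.

Step 6
Reactants: 9 (2S,3S)-5-oxo-3-[(triethylsilyl)oxy]oxolane-2-carbaldehyde
Product: 10 (4S,5R)-5-(2-methylprop-1-en-1-yl)-4-[(triethylsilyl)oxy]oxolan-2-one
Conditions: iPrPPh3+ I−, n-BuLi, THF, 0 °C; then 9, −78 to 0 °C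
Reagents that add atoms: isopropyltriphenylphosphonium iodide CC(C)[P+](c1ccccc1)(c1ccccc1)c1ccccc1.[I-]
Why: Wittig olefination with the non-stabilised isopropylidene ylide adds to the aldehyde far faster than to the lactone at −78 °C and, because the new alkene carries two identical methyl groups, raises no geometry question.

Step 7
Reactants: 10 (4S,5R)-5-(2-methylprop-1-en-1-yl)-4-[(triethylsilyl)oxy]oxolan-2-one
Product: 12 (4S,5R)-3-(1-hydroxyethyl)-5-(2-methylprop-1-en-1-yl)-4-[(triethylsilyl)oxy]oxolan-2-one (diastereomer mixture at C3 and the carbinol carbon), via lithium lactone enolate 11 (not isolated)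
Conditions: LDA (LiN(iPr)2), THF, −78 °C; CH3CHO, −78 °C; aq NH4Cl
Reagents that add atoms: acetaldehyde CC=O
Why: Aldol addition of the lithium enolate, which is stable to β-elimination of the silyloxy group at −78 °C, installs C9 and C10, and both new stereocentres are erased in step 8, so their configuration is irrelevant.

Step 8
Reactants: 12 (4S,5R)-3-(1-hydroxyethyl)-5-(2-methylprop-1-en-1-yl)-4-[(triethylsilyl)oxy]oxolan-2-one
Product: 14 (3E,4S,5R)-3-ethylidene-5-(2-methylprop-1-en-1-yl)-4-[(triethylsilyl)oxy]oxolan-2-one, via secondary mesylate 13 (not isolated)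
Conditions: MsCl, Et3N, CH2Cl2, 0 °C; then DBU, 0 °C to rt
Reagents that add atoms: none
Why: Mesylation followed by E1cB elimination expels the better leaving group (mesylate, not the silyloxy group) and should favour the E-ethylidene lactone; any Z isomer converges to the same dienol ether in step 9.

Step 9
Reactants: 14 (3E,4S,5R)-3-ethylidene-5-(2-methylprop-1-en-1-yl)-4-[(triethylsilyl)oxy]oxolan-2-one
Product: 16 tert-butyl({(4S,5R)-3-ethenyl-5-(2-methylprop-1-en-1-yl)-4-[(triethylsilyl)oxy]-4,5-dihydrofuran-2-yl}oxy)dimethylsilane, via lithium dienolate 15 (not isolated)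
Conditions: LDA (LiN(iPr)2), DMPU, THF, −78 °C; TBSCl, −78 °C; pentane, filter, use crude
Reagents that add atoms: tert-butyl(chloro)dimethylsilane CC(C)(C)[Si](C)(C)Cl
Why: Kinetic γ-deprotonation of the α-alkylidene lactone at its methyl group gives the extended enolate, and O-silylation by the hard silyl chloride in THF/DMPU at −78 °C traps it as the silyl dienol ether before β-elimination can occur; C12 and C13 are not involved.

Step 10
Reactants: 5 (2Z,6E)-3,7-dimethyl-8-oxoocta-2,6-dien-1-yl (2E)-3-methylpent-2-enoate; 16 tert-butyl({(4S,5R)-3-ethenyl-5-(2-methylprop-1-en-1-yl)-4-[(triethylsilyl)oxy]-4,5-dihydrofuran-2-yl}oxy)dimethylsilane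
Product: 18 (2Z,6E,8S)-8-hydroxy-3,7-dimethyl-10-{(3E,4S,5R)-5-(2-methylprop-1-en-1-yl)-2-oxo-4-[(triethylsilyl)oxy]oxolan-3-ylidene}deca-2,6-dien-1-yl (2E)-3-methylpent-2-enoate, via C8 trichlorosilyl ether 17 (not isolated)
Conditions: SiCl4 (1.1 equiv), (S,S)-bisphosphoramide [pentane-1,5-diyl-linked bis-phosphoramide of (S)-N,N'-dimethyl-1,1'-binaphthyl-2,2'-diamine] (5 mol %), iPr2NEt (10 mol %), CH2Cl2, −78 °C; aq NaHCO3
Reagents that add atoms: none
Why: The chiral bisphosphoramide binds SiCl4 and ionises it to a trichlorosilyl cation that activates only the aldehyde of 5, the terminal CH2 (C9) of the 2-silyloxydiene 16 attacks C8 through an open transition state, and loss of the silyl group as the chlorosilane re-forms the lactone C=O with its exocyclic C10=C11 alkene, which is a Lewis-base-catalysed vinylogous Mukaiyama aldol reaction, a known class for ester-derived silyl dienol ethers and conjugated aldehydes. No ring is closed. The only new stereocentre, C8, is set by the catalyst: the (S,S)-bisphosphoramide is expected to direct attack to the Si face of the α-methyl enal (its antipode being Re-selective in this reaction class), which gives 8S, and the C12 and C13 centres of 16, four and five bonds away, should not override it. Attack at γ (C9) instead of α (C11) is secured by the fully substituted, silyloxy-flanked C11 and by the bulk of the catalyst-bound aldehyde, and 1,2-addition is secured by the substituted β-carbon of the enal. The E geometry of C10=C11 (C9 cis to C12) follows from reaction through the s-trans diene conformer, in which the vinyl group avoids the silyloxy group of the ketene acetal, and this geometry also prevents the C8 hydroxyl from translactonising. The allylic ester, the trisubstituted alkenes and the triethylsilyl ether should be inert to SiCl4 at −78 °C in the presence of iPr2NEt.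

Step 11
Reactants: 18 the 8S alcohol
Product: 19 (2Z,6E,8S)-8-acetoxy-3,7-dimethyl-10-{(3E,4S,5R)-5-(2-methylprop-1-en-1-yl)-2-oxo-4-[(triethylsilyl)oxy]oxolan-3-ylidene}deca-2,6-dien-1-yl (2E)-3-methylpent-2-enoate
Conditions: Ac2O, pyridine, DMAP (cat.), CH2Cl2, 0 °C
Reagents that add atoms: acetic anhydride CC(=O)OC(C)=O
Why: DMAP-catalysed acylation of the only free hydroxyl group proceeds with retention at C8 under conditions too weakly basic to cause vinylogous elimination.

Step 12
Reactants: 19 the C12 triethylsilyl ether of the target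
Product: 20 target, (2Z,6E,8S)-8-acetoxy-10-[(3E,4S,5R)-4-hydroxy-5-(2-methylprop-1-en-1-yl)-2-oxooxolan-3-ylidene]-3,7-dimethyldeca-2,6-dien-1-yl (2E)-3-methylpent-2-enoate
Conditions: HF·pyridine, pyridine, THF, 0 °C
Reagents that add atoms: none
Why: Fluoride-driven cleavage of the Si–O bond under buffered, slightly acidic conditions frees the C12 hydroxyl and avoids the basic conditions that could eliminate the C8 acetate through the vinylogous position C9 or hydrolyse the esters.

**Compound list**

1 | nerol, (2Z)-3,7-dimethylocta-2,6-dien-1-ol | CC(C)=CCC/C(C)=C\CO | starting material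
2 | (2E)-3-methylpent-2-enoic acid | CC/C(C)=C/C(=O)O | starting material
3 | (2Z)-3,7-dimethylocta-2,6-dien-1-yl (2E)-3-methylpent-2-enoate | CC/C(C)=C/C(=O)OC/C=C(/C)CCC=C(C)C | intermediate
4 | (2Z,6E)-8-hydroxy-3,7-dimethylocta-2,6-dien-1-yl (2E)-3-methylpent-2-enoate | CC/C(C)=C/C(=O)OC/C=C(/C)CC/C=C(\C)CO | intermediate (not isolated)
5 | (2Z,6E)-3,7-dimethyl-8-oxoocta-2,6-dien-1-yl (2E)-3-methylpent-2-enoate | CC/C(C)=C/C(=O)OC/C=C(/C)CC/C=C(\C)C=O | intermediate
6 | 2-deoxy-D-ribose (drawn as the open-chain aldehyde) | O=CC[C@H](O)[C@H](O)CO | starting material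
7 | 2-deoxy-D-ribono-1,4-lactone, (4S,5R)-4-hydroxy-5-(hydroxymethyl)oxolan-2-one | O=C1C[C@H](O)[C@@H](CO)O1 | intermediate
8 | (4S,5R)-4-[(triethylsilyl)oxy]-5-{[(triethylsilyl)oxy]methyl}oxolan-2-one | O=C1C[C@H](O[Si](CC)(CC)CC)[C@@H](CO[Si](CC)(CC)CC)O1 | intermediate
9 | (2S,3S)-5-oxo-3-[(triethylsilyl)oxy]oxolane-2-carbaldehyde | O=C1C[C@H](O[Si](CC)(CC)CC)[C@@H](C=O)O1 | intermediate
10 | (4S,5R)-5-(2-methylprop-1-en-1-yl)-4-[(triethylsilyl)oxy]oxolan-2-one | O=C1C[C@H](O[Si](CC)(CC)CC)[C@@H](C=C(C)C)O1 | intermediate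
11 | lithium enolate of 10 | [Li+].[O-]C1=C[C@H](O[Si](CC)(CC)CC)[C@@H](C=C(C)C)O1 | intermediate (not isolated)
12 | (4S,5R)-3-(1-hydroxyethyl)-5-(2-methylprop-1-en-1-yl)-4-[(triethylsilyl)oxy]oxolan-2-one, diastereomer mixture | CC(O)C1C(=O)O[C@H](C=C(C)C)[C@H]1O[Si](CC)(CC)CC | intermediate
13 | methanesulfonate of 12 | CC(OS(C)(=O)=O)C1C(=O)O[C@H](C=C(C)C)[C@H]1O[Si](CC)(CC)CC | intermediate (not isolated)
14 | (3E,4S,5R)-3-ethylidene-5-(2-methylprop-1-en-1-yl)-4-[(triethylsilyl)oxy]oxolan-2-one | C/C=C1/C(=O)O[C@H](C=C(C)C)[C@H]1O[Si](CC)(CC)CC | intermediate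
15 | lithium dienolate of 14 | [Li+].[O-]C1=C(C=C)[C@H](O[Si](CC)(CC)CC)[C@@H](C=C(C)C)O1 | intermediate (not isolated)
16 | tert-butyl({(4S,5R)-3-ethenyl-5-(2-methylprop-1-en-1-yl)-4-[(triethylsilyl)oxy]-4,5-dihydrofuran-2-yl}oxy)dimethylsilane | C=CC1=C(O[Si](C)(C)C(C)(C)C)O[C@H](C=C(C)C)[C@H]1O[Si](CC)(CC)CC | intermediate
17 | C8 trichlorosilyl ether of 18 | CC/C(C)=C/C(=O)OC/C=C(/C)CC/C=C(\C)[C@H](C/C=C1/C(=O)O[C@H](C=C(C)C)[C@H]1O[Si](CC)(CC)CC)O[Si](Cl)(Cl)Cl | intermediate (not isolated)
18 | (2Z,6E,8S)-8-hydroxy-3,7-dimethyl-10-{(3E,4S,5R)-5-(2-methylprop-1-en-1-yl)-2-oxo-4-[(triethylsilyl)oxy]oxolan-3-ylidene}deca-2,6-dien-1-yl (2E)-3-methylpent-2-enoate | CC/C(C)=C/C(=O)OC/C=C(/C)CC/C=C(\C)[C@H](C/C=C1/C(=O)O[C@H](C=C(C)C)[C@H]1O[Si](CC)(CC)CC)O | intermediate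
19 | 8-O-acetate of 18 | CC/C(C)=C/C(=O)OC/C=C(/C)CC/C=C(\C)[C@H](C/C=C1/C(=O)O[C@H](C=C(C)C)[C@H]1O[Si](CC)(CC)CC)OC(C)=O | intermediate
20 | (2Z,6E,8S)-8-acetoxy-10-[(3E,4S,5R)-4-hydroxy-5-(2-methylprop-1-en-1-yl)-2-oxooxolan-3-ylidene]-3,7-dimethyldeca-2,6-dien-1-yl (2E)-3-methylpent-2-enoate | CC/C(C)=C/C(=O)OC/C=C(/C)CC/C=C(\C)[C@H](C/C=C1/C(=O)O[C@H](C=C(C)C)[C@H]1O)OC(C)=O | target

**Step count and risks**

Total steps: 12. Longest linear sequence: 10 steps (steps 3 to 12, from 2-deoxy-D-ribose).

Steps most likely to fail: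

1. Step 10. What may go wrong: insufficient discrimination between the two faces of the aldehyde, so that both C8 epimers form. The fallback sets out from 5 and 16 and comes back at 18. The two fragments would be joined without a chiral catalyst (BF3·OEt2, CH2Cl2, −78 °C) to give the C8-epimeric alcohol mixture F1. Dess–Martin periodinane buffered with NaHCO3 would oxidise it to the C8 ketone F2. Corey–Bakshi–Shibata reduction ((R)-2-methyl-CBS-oxazaborolidine, catecholborane, toluene, −78 °C), with the α-methyl alkenyl group acting as the large substituent, would then return the 8S alcohol 18 under reagent control.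

2. Step 9. What may go wrong: β-elimination of the C12 silyloxy group from the lithium dienolate, or conjugate addition of the amide base, before O-silylation. The fallback sets out from 14 and comes back at 18. The triethylsilyl ether would be removed (HF·pyridine, THF) to give the hydroxy ethylidene lactone F3. With 2.3 equiv of LDA (LiN(iPr)2) and DMPU the alkoxide–dienolate dianion would form, in which the C12 oxygen is an oxide and cannot leave. Double silylation with Et3SiCl would give the bis(triethylsilyl) dienol ether F4, which would take the place of 16 in step 10 and deliver 18 directly.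

3. Step 6. What may go wrong: epimerisation at the α-carbon or β-elimination of the silyloxy group of the aldehyde under the basic ylide. The fallback sets out from 9 and comes back at 10. Non-basic methylenation (Zn, CH2Br2, TiCl4, THF, 0 °C) would give the vinyl lactone F5. Cross-metathesis with excess 2-methylbut-2-ene (second-generation Grubbs catalyst, RuCl2(=CHPh)(PCy3)(H2IMes), CH2Cl2, 40 °C) would then install the two methyl groups and give 10.

**Further compounds**

F1 | step 10 | (2Z,6E,8RS)-8-hydroxy-3,7-dimethyl-10-{(3E,4S,5R)-5-(2-methylprop-1-en-1-yl)-2-oxo-4-[(triethylsilyl)oxy]oxolan-3-ylidene}deca-2,6-dien-1-yl (2E)-3-methylpent-2-enoate, C8 epimer mixture | CC/C(C)=C/C(=O)OC/C=C(/C)CC/C=C(\C)C(O)C/C=C1/C(=O)O[C@H](C=C(C)C)[C@H]1O[Si](CC)(CC)CC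
F2 | step 10 | (2Z,6E)-3,7-dimethyl-10-{(3E,4S,5R)-5-(2-methylprop-1-en-1-yl)-2-oxo-4-[(triethylsilyl)oxy]oxolan-3-ylidene}-8-oxodeca-2,6-dien-1-yl (2E)-3-methylpent-2-enoate | CC/C(C)=C/C(=O)OC/C=C(/C)CC/C=C(\C)C(=O)C/C=C1/C(=O)O[C@H](C=C(C)C)[C@H]1O[Si](CC)(CC)CC
F3 | step 9 | (3E,4S,5R)-3-ethylidene-4-hydroxy-5-(2-methylprop-1-en-1-yl)oxolan-2-one | C/C=C1/C(=O)O[C@H](C=C(C)C)[C@H]1O
F4 | step 9 | {[(4S,5R)-3-ethenyl-5-(2-methylprop-1-en-1-yl)-4-[(triethylsilyl)oxy]-4,5-dihydrofuran-2-yl]oxy}triethylsilane | C=CC1=C(O[Si](CC)(CC)CC)O[C@H](C=C(C)C)[C@H]1O[Si](CC)(CC)CC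
F5 | step 6 | (4S,5R)-5-ethenyl-4-[(triethylsilyl)oxy]oxolan-2-one | O=C1C[C@H](O[Si](CC)(CC)CC)[C@@H](C=C)O1
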